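**Plan**

1. Retrosynthesis: cut the isovalerate C–O bond, then the aryl ether O–CH2 bond, then both ring bonds C1–C2 and C5–C6 of the cyclohex-3-ene at once as a retro-[4+2] (target locants: C1 carries the ester, C4 the methyl, C5 the CH2OAr, C6 is CMe2). The C4 methyl is traced back to a carbonyl.
2. Enabling feature: the C3=C4 alkene lies between the two cut bonds, so the carbocycle is the Diels–Alder adduct of a C5=C4–C3=C2 diene and the C6=C1 silyl enol ether of isobutyraldehyde. The methyl carbon on C4 and the CH2O carbon on C5 sit on adjacent ring atoms and can be tied through oxygen into a butenolide, a five-membered ring the target lacks.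
3. That temporary ring makes the diene a 2-acyl diene (electrophilic at C5, so CMe2 bonds there), locks the enoate s-trans, and carries a menthyloxy acetal centre as the only source of absolute configuration.
4. Forward: bromination and Stille vinylation of the chiral butenolide give the diene; the cycloaddition builds the carbocycle; LiAlH4 opens the temporary ring and ejects menthol; the allylic CH2OH is reduced to the C4 methyl; Williamson ether with umbelliferone, desilylation and acylation finish.
5. Stereochemistry: C5 is set by addition anti to the menthyloxy group, C1 by endo placement of the silyloxy group (cis to the C5 side chain); the acetal centre is then erased as CH2.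

Key step: step 4

Assumption: compound 1, the (5R)-menthyloxy butenolide (menthyl = (1R,2S,5R)-5-methyl-2-(propan-2-yl)cyclohexyl), is taken as a purchasable enantiopure building block whose acetal centre stays configurationally stable through steps 1–4.

**Route**

Step 1
Reactants: 1 (5R)-5-{[(1R,2S,5R)-menthyl]oxy}furan-2(5H)-one
Product: 3 (5R)-3-bromo-5-{[(1R,2S,5R)-menthyl]oxy}furan-2(5H)-one, via trans-3,4-dibromolactone 2 (not isolated)
Conditions: Br2, CH2Cl2, 0 °C; then Et3N, 0 °C → rt
Reagents that add atoms: bromine, BrBr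
Why: Bromination–dehydrobromination: anti addition of Br2 to the enoate gives dibromide 2, from which Et3N removes the acidic C-3 proton and the C-4 bromide (E1cB) to leave the α-bromobutenolide with the acetal centre untouched.

Step 2
Reactants: 3 (5R)-3-bromo-5-{[(1R,2S,5R)-menthyl]oxy}furan-2(5H)-one
Product: 4 (5R)-3-ethenyl-5-{[(1R,2S,5R)-menthyl]oxy}furan-2(5H)-one
Conditions: tributyl(vinyl)stannane, Pd(PPh3)4 (cat.), CuI (cat.), DMF, 50 °C; diene used at once
Reagents that add atoms: tributyl(vinyl)stannane, C=C[Sn](CCCC)(CCCC)CCCC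
Why: Stille coupling of an α-bromoenoate with a vinylstannane under neutral conditions should give the cross-conjugated 2-acyl diene without disturbing the acid- and base-sensitive acetal.

Step 3
Reactants: 5 2-methylpropanal (isobutyraldehyde)
Product: 6 tert-butyl(dimethyl)[(2-methylprop-1-en-1-yl)oxy]silane
Conditions: TBSOTf, Et3N, CH2Cl2, 0 °C → rt
Reagents that add atoms: tert-butyldimethylsilyl trifluoromethanesulfonate, CC(C)(C)[Si](C)(C)OS(=O)(=O)C(F)(F)F
Why: Silyl enol ether formation by soft enolisation and O-silylation of the aldehyde; no E/Z issue arises because the β-carbon carries two methyl groups.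

Step 4
Reactants: 4 (5R)-3-ethenyl-5-{[(1R,2S,5R)-menthyl]oxy}furan-2(5H)-one and 6 tert-butyl(dimethyl)[(2-methylprop-1-en-1-yl)oxy]silane
Product: 7 (3R,3aR,5R)-5-{[tert-butyl(dimethyl)silyl]oxy}-4,4-dimethyl-3-{[(1R,2S,5R)-menthyl]oxy}-3a,4,5,6-tetrahydro-2-benzofuran-1(3H)-one
Conditions: 6 (3 equiv), toluene, 110 °C, sealed tube, BHT (cat.)
Reagents that add atoms: none
Why: Inverse-electron-demand Diels–Alder reaction: the α-vinylbutenolide 4 is a 2-acyl-1,3-diene with its largest LUMO coefficient at the ring β-carbon, and silyl enol ether 6 has its largest HOMO coefficient at CMe2, so a concerted, asynchronous [4+2] joins CMe2 to the β-carbon (the leading bond, Mukaiyama–Michael-like) and the oxygen-bearing carbon to the vinyl terminus. The closest known reaction type is the cycloaddition of 2-carbonyl-substituted dienes and related electron-poor dienes with enol ethers. The cyclohexene is the only ring closed, by an intermolecular suprafacial [4+2] that leaves the new C7=C7a alkene conjugated with the lactone carbonyl. The ring-fusion centre C-3a is controlled by the neighbouring menthyloxy acetal carbon, the dienophile adding to the diene face anti to that group; C-5 is controlled by the endo orientation of the silyloxy group, which brings it cis to the C-3a–C-3 bond because C-3 is the outside substituent of the diene terminus. Regioselectivity is secured by the lactone carbonyl at the 2-position of the diene, periselectivity by the ring, which locks the enoate s-trans so that no oxa-diene cycloaddition can compete, and facial selectivity by the acetal substituent. Only the endo preference rests on secondary orbital and electrostatic effects and is the point to watch.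

Step 5
Reactants: 7 (3R,3aR,5R)-5-{[tert-butyl(dimethyl)silyl]oxy}-4,4-dimethyl-3-{[(1R,2S,5R)-menthyl]oxy}-3a,4,5,6-tetrahydro-2-benzofuran-1(3H)-one
Product: 8 [(1S,5R)-5-{[tert-butyl(dimethyl)silyl]oxy}-6,6-dimethylcyclohex-2-ene-1,2-diyl]dimethanol
Conditions: LiAlH4, Et2O, −20 → 0 °C
Reagents that add atoms: none
Why: Hydride reduction of the pseudo-ester: 1,2-reduction of the lactone carbonyl gives the allylic alcohol, the freed hemiacetal collapses to an aldehyde with loss of menthol and is reduced to the second primary alcohol, so the temporary ring and the auxiliary stereocentre are removed in one operation.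

Step 6
Reactants: 8 [(1S,5R)-5-{[tert-butyl(dimethyl)silyl]oxy}-6,6-dimethylcyclohex-2-ene-1,2-diyl]dimethanol
Product: 10 [(1S,5R)-5-{[tert-butyl(dimethyl)silyl]oxy}-2,6,6-trimethylcyclohex-2-en-1-yl]methyl methanesulfonate, via bis-mesylate 9 (not isolated)
Conditions: MsCl, Et3N, THF, −40 °C; then LiEt3BH, −78 °C
Reagents that add atoms: methanesulfonyl chloride, CS(Cl)(=O)=O
Why: Sulfonylation of both primary alcohols followed by chemoselective SN2 hydride displacement: the unhindered allylic mesylate should be reduced by LiEt3BH at −78 °C much faster than the β-branched alkyl mesylate, and with no free hydroxyl present the five-membered cyclic ether cannot form.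

Step 7
Reactants: 10 [(1S,5R)-5-{[tert-butyl(dimethyl)silyl]oxy}-2,6,6-trimethylcyclohex-2-en-1-yl]methyl methanesulfonate and 11 7-hydroxy-2H-chromen-2-one (umbelliferone)
Product: 12 7-{[(1S,5R)-5-{[tert-butyl(dimethyl)silyl]oxy}-2,6,6-trimethylcyclohex-2-en-1-yl]methoxy}-2H-chromen-2-one
Conditions: Cs2CO3, DMF, 70 °C
Reagents that add atoms: none
Why: Williamson ether synthesis: the weakly basic coumarin-7-olate should displace the primary mesylate by SN2 without affecting the silyl ether, the alkene or the coumarin lactone.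

Step 8
Reactants: 12 7-{[(1S,5R)-5-{[tert-butyl(dimethyl)silyl]oxy}-2,6,6-trimethylcyclohex-2-en-1-yl]methoxy}-2H-chromen-2-one
Product: 13 7-{[(1S,5R)-5-hydroxy-2,6,6-trimethylcyclohex-2-en-1-yl]methoxy}-2H-chromen-2-one
Conditions: HF·pyridine, THF, 0 °C → rt
Reagents that add atoms: none
Why: Fluoride-mediated silyl ether cleavage under mildly acidic conditions that should leave the coumarin, the aryl ether and the trisubstituted alkene intact.

Step 9
Reactants: 13 7-{[(1S,5R)-5-hydroxy-2,6,6-trimethylcyclohex-2-en-1-yl]methoxy}-2H-chromen-2-one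
Product: 14 (1R,5S)-4,6,6-trimethyl-5-{[(2-oxo-2H-chromen-7-yl)oxy]methyl}cyclohex-3-en-1-yl 3-methylbutanoate
Conditions: 3-methylbutanoyl chloride, Et3N, DMAP (cat.), CH2Cl2, 0 °C → rt
Reagents that add atoms: 3-methylbutanoyl chloride, CC(C)CC(Cl)=O
Why: DMAP-catalysed acylation of the hindered secondary alcohol, with retention at the carbinol carbon, should give the target.

**Compound list**

1 | (5R)-5-{[(1R,2S,5R)-5-methyl-2-(propan-2-yl)cyclohexyl]oxy}furan-2(5H)-one | O=C1O[C@@H](O[C@@H]2C[C@H](C)CC[C@H]2C(C)C)C=C1 | starting material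
2 | (3S,4S,5R)-3,4-dibromo-5-{[(1R,2S,5R)-menthyl]oxy}oxolan-2-one (3,4-trans; Br at C-4 trans to the menthyloxy group) | O=C1O[C@@H](O[C@@H]2C[C@H](C)CC[C@H]2C(C)C)[C@H](Br)[C@H]1Br | intermediate (not isolated)
3 | (5R)-3-bromo-5-{[(1R,2S,5R)-menthyl]oxy}furan-2(5H)-one | O=C1O[C@@H](O[C@@H]2C[C@H](C)CC[C@H]2C(C)C)C=C1Br | intermediate
4 | (5R)-3-ethenyl-5-{[(1R,2S,5R)-menthyl]oxy}furan-2(5H)-one | O=C1O[C@@H](O[C@@H]2C[C@H](C)CC[C@H]2C(C)C)C=C1C=C | intermediate
5 | 2-methylpropanal | CC(C)C=O | starting material
6 | tert-butyl(dimethyl)[(2-methylprop-1-en-1-yl)oxy]silane | CC(C)=CO[Si](C)(C)C(C)(C)C | intermediate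
7 | (3R,3aR,5R)-5-{[tert-butyl(dimethyl)silyl]oxy}-4,4-dimethyl-3-{[(1R,2S,5R)-menthyl]oxy}-3a,4,5,6-tetrahydro-2-benzofuran-1(3H)-one | O=C1O[C@@H](O[C@@H]2C[C@H](C)CC[C@H]2C(C)C)[C@H]3C1=CC[C@@H](O[Si](C)(C)C(C)(C)C)C3(C)C | intermediate
8 | [(1S,5R)-5-{[tert-butyl(dimethyl)silyl]oxy}-6,6-dimethylcyclohex-2-ene-1,2-diyl]dimethanol | OCC1=CC[C@@H](O[Si](C)(C)C(C)(C)C)C(C)(C)[C@H]1CO | intermediate
9 | [(1S,5R)-5-{[tert-butyl(dimethyl)silyl]oxy}-6,6-dimethylcyclohex-2-ene-1,2-diyl]bis(methylene) dimethanesulfonate | CS(=O)(=O)OCC1=CC[C@@H](O[Si](C)(C)C(C)(C)C)C(C)(C)[C@H]1COS(C)(=O)=O | intermediate (not isolated)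
10 | [(1S,5R)-5-{[tert-butyl(dimethyl)silyl]oxy}-2,6,6-trimethylcyclohex-2-en-1-yl]methyl methanesulfonate | CC1=CC[C@@H](O[Si](C)(C)C(C)(C)C)C(C)(C)[C@H]1COS(C)(=O)=O | intermediate
11 | 7-hydroxy-2H-chromen-2-one (umbelliferone) | Oc1ccc2ccc(=O)oc2c1 | starting material
12 | 7-{[(1S,5R)-5-{[tert-butyl(dimethyl)silyl]oxy}-2,6,6-trimethylcyclohex-2-en-1-yl]methoxy}-2H-chromen-2-one | CC1=CC[C@@H](O[Si](C)(C)C(C)(C)C)C(C)(C)[C@H]1COc1ccc2ccc(=O)oc2c1 | intermediate
13 | 7-{[(1S,5R)-5-hydroxy-2,6,6-trimethylcyclohex-2-en-1-yl]methoxy}-2H-chromen-2-one | CC1=CC[C@@H](O)C(C)(C)[C@H]1COc1ccc2ccc(=O)oc2c1 | intermediate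
14 | (1R,5S)-4,6,6-trimethyl-5-{[(2-oxo-2H-chromen-7-yl)oxy]methyl}cyclohex-3-en-1-yl 3-methylbutanoate | CC1=CC[C@@H](OC(=O)CC(C)C)C(C)(C)[C@H]1COc1ccc2ccc(=O)oc2c1 | target

**Step count**

Total steps: 9. Longest linear sequence: 8 (steps 1, 2, 4, 5, 6, 7, 8, 9).

**Steps most likely to fail**

Step 4. The cycloaddition may proceed with insufficient endo preference, so that the silyloxy-bearing carbon forms as a mixture of epimers; regiochemistry and facial selectivity are not in doubt. In the fallback, the stereocentre is set by substrate control instead of by the cycloaddition, and the mixture is carried through steps 5–8 unchanged. The fallback sets out from alcohol 13, then an epimer mixture at the carbinol carbon. Dess–Martin oxidation (NaHCO3-buffered CH2Cl2) should give 7-{[(1S)-2,6,6-trimethyl-5-oxocyclohex-2-en-1-yl]methoxy}-2H-chromen-2-one F1. Luche reduction (NaBH4, CeCl3, MeOH, −40 °C) should then deliver hydride axially to this ketone next to the gem-dimethyl carbon, giving the equatorial alcohol cis to the side chain. The route is rejoined at 13 as a single isomer.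

Step 6. The hydride may fail to discriminate (attack on the second mesylate, at sulfur, or SN2′ delivery), or a mono-mesylate may cyclise onto the neighbouring hydroxyl before the second sulfonylation. In the fallback, which sets out from diol 8, the two hydroxyls are told apart in the activation step. Corey–Kim chlorination (NCS, Me2S, CH2Cl2, −20 → 0 °C) converts only the allylic alcohol and should give [(1R,5R)-5-{[tert-butyl(dimethyl)silyl]oxy}-2-(chloromethyl)-6,6-dimethylcyclohex-2-en-1-yl]methanol F2. LiEt3BH (THF, −78 °C) should reduce the allylic chloride to [(1S,5R)-5-{[tert-butyl(dimethyl)silyl]oxy}-2,6,6-trimethylcyclohex-2-en-1-yl]methanol F3. Mitsunobu etherification of this alcohol with 11 (PPh3, DIAD, THF) rejoins the route at 12, so the sulfonate displacement of step 7 is bypassed as well.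

Step 5. Hydride may add in conjugate fashion to the alkylidene lactone, or the transient α-branched aldehyde may enolise before it is reduced. In the fallback, which sets out from 7, the reduction is split into two chemoselective stages. i-Bu2AlH (1.1 equiv, CH2Cl2, −78 °C) should stop at (3R,3aR,5R)-5-{[tert-butyl(dimethyl)silyl]oxy}-4,4-dimethyl-3-{[(1R,2S,5R)-menthyl]oxy}-1,3,3a,4,5,6-hexahydro-2-benzofuran-1-ol F4 (C-1 epimers). Luche reduction (NaBH4, CeCl3, MeOH, 0 °C) of its ring-opened dialdehyde form, with loss of menthol, should give clean 1,2-reduction and rejoin the route at diol 8.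

**Further compounds**

F1 | step 4 | 7-{[(1S)-2,6,6-trimethyl-5-oxocyclohex-2-en-1-yl]methoxy}-2H-chromen-2-one | CC1=CCC(=O)C(C)(C)[C@H]1COc1ccc2ccc(=O)oc2c1
F2 | step 6 | [(1R,5R)-5-{[tert-butyl(dimethyl)silyl]oxy}-2-(chloromethyl)-6,6-dimethylcyclohex-2-en-1-yl]methanol | ClCC1=CC[C@@H](O[Si](C)(C)C(C)(C)C)C(C)(C)[C@H]1CO
F3 | step 6 | [(1S,5R)-5-{[tert-butyl(dimethyl)silyl]oxy}-2,6,6-trimethylcyclohex-2-en-1-yl]methanol | CC1=CC[C@@H](O[Si](C)(C)C(C)(C)C)C(C)(C)[C@H]1CO
F4 | step 5 | (3R,3aR,5R)-5-{[tert-butyl(dimethyl)silyl]oxy}-4,4-dimethyl-3-{[(1R,2S,5R)-menthyl]oxy}-1,3,3a,4,5,6-hexahydro-2-benzofuran-1-ol (C-1 epimers) | OC1O[C@@H](O[C@@H]2C[C@H](C)CC[C@H]2C(C)C)[C@H]3C1=CC[C@@H](O[Si](C)(C)C(C)(C)C)C3(C)C
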